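**Retrosynthetic overview**
1. Target 11 ⇐ depside aldehyde 10 by a final Pinnick oxidation, so the B-ring acid never needs a protecting group.
2. 10 ⇐ ester C–O bond between A-ring acid 8 and B-ring phenol aldehyde 7.
3. 7 and 8 both ⇐ 3-methoxy-5-pentylphenol 5 (para-formylation versus ortho-carboxylation); 5 ⇐ diether 4 by mono-demethylation.
4. Key C–C bond: ArCH2–C4H9 of 4 ⇐ 3,5-dimethoxybenzaldehyde 1, used as its N–H hydrazone (a benzyl carbanion equivalent, i.e. carbonyl umpolung), plus 1-bromobutane 2. Both carbons are natively electrophilic, and one step replaces the usual dithiane alkylation/desulfurisation sequence.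
5. No ring is formed: both benzene rings come from 1.

Assumption: the target has no stereocentre, so the "single enantiomer" is the compound itself; ionised forms of a product that exist only until acidic work-up (phenolate, carboxylate, magnesium chelate) are not counted as separate compounds.

**Step 1**
Reactants: 1 3,5-dimethoxybenzaldehyde; 2 1-bromobutane
Product: 4 1,3-dimethoxy-5-pentylbenzene, via aldehyde hydrazone 3 (not isolated)
Conditions: N2H4·H2O (1.2 equiv), THF, rt, 1 h, 4 Å MS; then 2 (1.5 equiv), Ni(cod)2 (10 mol%), dtbbpy (12 mol%), K3PO4 (2 equiv), THF/dioxane, 60 °C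
Reagents that add atoms: hydrazine hydrate, NN.O (its two N atoms are in intermediate 3 only and leave as N2)
Why: Nickel-catalysed denitrogenative cross-coupling of an N-unsubstituted hydrazone with an unactivated primary alkyl bromide (carbonyl umpolung through the Wolff–Kishner-type carbanion equivalent): deprotonated 3 meets the butyl–nickel species from 2 and the C–C bond forms with loss of N2, so the formerly electrophilic aldehyde carbon is joined to the electrophilic bromide carbon and arrives directly at the CH2 level; no stereocentre is formed.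

**Step 2**
Reactants: 4 1,3-dimethoxy-5-pentylbenzene
Product: 5 3-methoxy-5-pentylphenol
Conditions: NaSEt (2.5 equiv), DMF, 140 °C, 3 h; then 1 M HCl
Reagents that add atoms: none
Why: Thiolate SN2 O-demethylation: after the first cleavage the ring is an electron-rich phenolate that resists a second attack, so the symmetric diether stops cleanly at the mono-phenol; no stereocentre is formed.

**Step 3**
Reactants: 5 3-methoxy-5-pentylphenol
Product: 7 4-hydroxy-2-methoxy-6-pentylbenzaldehyde, via aryl iminium chloride 6 (not isolated)
Conditions: POCl3 (1.2 equiv), DMF, 0 °C to rt, 12 h; then H2O, 50 °C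
Reagents that add atoms: N,N-dimethylformamide, CN(C)C=O (formyl carbon; its NMe2 stays in 6 only); phosphoryl chloride, O=P(Cl)(Cl)Cl (chloride of 6 only); water, O (carbonyl oxygen of 7)
Why: Vilsmeier–Haack formylation: the chloroiminium electrophile attacks mainly para to the free OH (C4, between OMe and pentyl), as for other 3-alkoxy-5-alkylphenols, and the minor chelated ortho-hydroxy isomer is far less polar and is removed on silica; no stereocentre is formed.

**Step 4**
Reactants: 5 3-methoxy-5-pentylphenol
Product: 8 2-hydroxy-4-methoxy-6-pentylbenzoic acid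
Conditions: MeOMgOCO2Me (2 M in DMF, 5 equiv), 120 °C, 3 h, N2 stream; then cold 2 M HCl, 0 °C
Reagents that add atoms: methylmagnesium carbonate (Stiles' reagent), COC(=O)O[Mg]OC
Why: Kolbe–Schmitt-type ortho-carboxylation with Stiles' reagent: the magnesium phenolate delivers CO2 to the ortho carbon that is para to OMe (C6, the same site that 5-alkylresorcinols and cannabinoid phenols carboxylate at) and the product is held as a magnesium salicylate chelate until cold acidification; no stereocentre is formed.

**Step 5**
Reactants: 8 2-hydroxy-4-methoxy-6-pentylbenzoic acid; 7 4-hydroxy-2-methoxy-6-pentylbenzaldehyde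
Product: 10 4-formyl-3-methoxy-5-pentylphenyl 2-hydroxy-4-methoxy-6-pentylbenzoate, via mixed trifluoroacetic anhydride 9 (not isolated)
Conditions: TFAA (3 equiv), toluene, rt, 4 h
Reagents that add atoms: trifluoroacetic anhydride, O=C(OC(=O)C(F)(F)F)C(F)(F)F (its CF3CO group is in intermediate 9 only; nothing remains in 10)
Why: Mixed-anhydride (TFAA) esterification as used for lichen depsides: the hindered acid is activated as 9 and acylates the unhindered para-OH of 7, while the A-ring 2-OH is hydrogen-bonded to its carbonyl and flanked, so it does not compete; no stereocentre is formed.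

**Step 6**
Reactants: 10 4-formyl-3-methoxy-5-pentylphenyl 2-hydroxy-4-methoxy-6-pentylbenzoate
Product: 11 2'-O-methylperlatolic acid
Conditions: NaClO2 (3 equiv), NaH2PO4 (3 equiv), 2-methyl-2-butene (20 equiv), t-BuOH/THF/H2O, 0 °C to rt
Reagents that add atoms: sodium chlorite, [Na+].[O-]Cl=O
Why: Pinnick (Lindgren) oxidation: chlorous acid converts the hindered aryl aldehyde into the acid at pH 3–4, where the aryl ester is stable, and 2-methyl-2-butene traps HOCl before it can chlorinate the electron-rich A ring; no stereocentre is formed.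

**Compound list**
1 | 3,5-dimethoxybenzaldehyde | COc1cc(OC)cc(C=O)c1 | starting material
2 | 1-bromobutane | CCCCBr | starting material
3 | (E)-(3,5-dimethoxybenzylidene)hydrazine | COc1cc(OC)cc(/C=N/N)c1 | intermediate (not isolated)
4 | 1,3-dimethoxy-5-pentylbenzene (olivetol dimethyl ether) | CCCCCc1cc(OC)cc(OC)c1 | intermediate
5 | 3-methoxy-5-pentylphenol | CCCCCc1cc(O)cc(OC)c1 | intermediate
6 | N-(4-hydroxy-2-methoxy-6-pentylbenzylidene)-N-methylmethanaminium chloride | CCCCCc1cc(O)cc(OC)c1C=[N+](C)C.[Cl-] | intermediate (not isolated)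
7 | 4-hydroxy-2-methoxy-6-pentylbenzaldehyde | CCCCCc1cc(O)cc(OC)c1C=O | intermediate
8 | 2-hydroxy-4-methoxy-6-pentylbenzoic acid | CCCCCc1cc(OC)cc(O)c1C(=O)O | intermediate
9 | 2-hydroxy-4-methoxy-6-pentylbenzoic trifluoroacetic anhydride | CCCCCc1cc(OC)cc(O)c1C(=O)OC(=O)C(F)(F)F | intermediate (not isolated)
10 | 4-formyl-3-methoxy-5-pentylphenyl 2-hydroxy-4-methoxy-6-pentylbenzoate | CCCCCc1cc(OC)cc(O)c1C(=O)Oc1cc(CCCCC)c(C=O)c(OC)c1 | intermediate
11 | 2'-O-methylperlatolic acid, 4-[(2-hydroxy-4-methoxy-6-pentylbenzoyl)oxy]-2-methoxy-6-pentylbenzoic acid | CCCCCc1cc(OC)cc(O)c1C(=O)Oc1cc(CCCCC)c(C(=O)O)c(OC)c1 | target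

**Step count**
Total: 6 steps. Longest linear sequence: 5 steps (1 → 2 → 3 or 4 → 5 → 6).

**Three steps most likely to fail**

Step 1 is the riskiest. The hydrazone can form the azine, be N-alkylated by 2, or simply reduce to 3,5-dimethoxytoluene, and butyl–nickel can β-eliminate; ligand and base will need screening. The fallback sets out from 1 and comes back at 4 by the classical dithiane acyl-anion route. Compound 1 with propane-1,3-dithiol and BF3·OEt2 in CH2Cl2 gives 2-(3,5-dimethoxyphenyl)-1,3-dithiane F1. n-BuLi in THF at −40 °C gives 2-(3,5-dimethoxyphenyl)-2-lithio-1,3-dithiane F2, which is alkylated with 2 to 2-butyl-2-(3,5-dimethoxyphenyl)-1,3-dithiane F3. Raney nickel in refluxing ethanol then removes the sulfur and gives 4.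

Step 4 may stop at partial conversion or carboxylate partly at the other ortho carbon (C2, between OH and OMe), and 8 decarboxylates if acidified warm. The fallback sets out from 5 and comes back at 8. Magnesium-mediated ortho-formylation (MgCl2, Et3N, paraformaldehyde, MeCN, reflux) gives 2-hydroxy-4-methoxy-6-pentylbenzaldehyde F4. This is also the minor isomer of step 3, so the two lots can be pooled. Pinnick oxidation (NaClO2, sulfamic acid, dioxane/H2O) then gives 8.

Step 5 joins a di-ortho-substituted acid to an electron-poor phenol. Acylation may be slow, and self-condensation through the A-ring 2-OH or trifluoroacetylation of 7 could take over. The fallback sets out from 8 and comes back at 10. Acetone, TFAA and TFA convert 8 into 7-methoxy-2,2-dimethyl-5-pentyl-4H-1,3-benzodioxin-4-one F5, which masks the 2-OH and activates the carboxyl at once. Heating F5 with 7 and Cs2CO3 in DMF at 60 °C opens the dioxinone at the carbonyl with loss of acetone and gives 10 after mild acid work-up.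

**Further compounds**
F1 | step 1 | 2-(3,5-dimethoxyphenyl)-1,3-dithiane | COc1cc(OC)cc(C2SCCCS2)c1
F2 | step 1 | 2-(3,5-dimethoxyphenyl)-2-lithio-1,3-dithiane | [Li]C1(c2cc(OC)cc(OC)c2)SCCCS1
F3 | step 1 | 2-butyl-2-(3,5-dimethoxyphenyl)-1,3-dithiane | CCCCC1(c2cc(OC)cc(OC)c2)SCCCS1
F4 | step 4 | 2-hydroxy-4-methoxy-6-pentylbenzaldehyde | CCCCCc1cc(OC)cc(O)c1C=O
F5 | step 5 | 7-methoxy-2,2-dimethyl-5-pentyl-4H-1,3-benzodioxin-4-one | CCCCCc1cc(OC)cc2OC(C)(C)OC(=O)c12
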